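**Retrosynthetic overview**
1. The aryl–vinyl bond is cut by a Heck disconnection (aryl bromide + acrylic acid), and the ester C–O bond by a Mitsunobu disconnection (primary alcohol + unprotected p-coumaric acid).
2. The dihydrofuran ring is the only ring built (both benzene rings are bought). Its O1–C2 bond comes from an intramolecular Mitsunobu etherification, with inversion, of an anti o-hydroxyphenethyl alcohol.
3. That alcohol comes from Felkin-controlled reduction of an o-hydroxybenzyl ketone whose α-methyl stereocentre derives from the (S)-Roche ester.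
4. Key C–C bond (future C3–C2): a carbene-generated acyl anion of the Roche aldehyde adds to the exocyclic CH2 of an o-quinone methide, released by fluoride from a silyl aryl ether/benzyl bromide.
5. Order: key C–C bond, then the carbinol centre, then the oxygen ring, then the coumarate ester, then the acrylic acid.

Assumption: the SMILES is read as (S) at ring carbon C2 and (S) at the side-chain carbon, both alkenes E; a one-flask sequence with a single work-up is counted as one step.

**Route**

Step 1
Reactants: 1 4-bromo-2-methylphenol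
Product: 2 (4-bromo-2-methylphenoxy)(tert-butyl)dimethylsilane
Conditions: TBSCl (1.1 equiv), imidazole (2.0 equiv), DMF, 23 °C
Reagents that add atoms: tert-butyldimethylsilyl chloride (TBSCl), CC(C)(C)[Si](C)(C)Cl
Why: Imidazole-mediated O-silylation masks the phenol as the fluoride-labile trigger needed in step 5 and suppresses ionic ring bromination in step 2; no stereocentre is involved.

Step 2
Reactants: 2 (4-bromo-2-methylphenoxy)(tert-butyl)dimethylsilane
Product: 3 [4-bromo-2-(bromomethyl)phenoxy](tert-butyl)dimethylsilane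
Conditions: NBS (1.05 equiv), azobisisobutyronitrile (5 mol%), PhCF3, 85 °C
Reagents that add atoms: N-bromosuccinimide (NBS), O=C1CCC(=O)N1Br
Why: Wohl–Ziegler radical bromination converts the aryl methyl group into the benzylic bromide, which together with the aryl silyl ether is a latent o-quinone methide.

Step 3
Reactants: 4 methyl (2S)-3-hydroxy-2-methylpropanoate ((S)-Roche ester)
Product: 5 methyl (2S)-2-methyl-3-[(triisopropylsilyl)oxy]propanoate
Conditions: TIPSCl (1.1 equiv), imidazole (2.0 equiv), DMF, 23 °C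
Reagents that add atoms: triisopropylsilyl chloride (TIPSCl), CC(C)[Si](Cl)(C(C)C)C(C)C
Why: Standard silylation of the primary alcohol gives a bulky, non-chelating ether that survives CsF in step 5 and reinforces Felkin control in step 6, leaving the chiral-pool (S) centre untouched.

Step 4
Reactants: 5 methyl (2S)-2-methyl-3-[(triisopropylsilyl)oxy]propanoate
Product: 6 (2S)-2-methyl-3-[(triisopropylsilyl)oxy]propanal
Conditions: i-Bu2AlH (1.1 equiv), CH2Cl2, −78 °C; aq. potassium sodium tartrate; crude aldehyde used at once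
Reagents that add atoms: none
Why: Partial ester reduction through an aluminium hemiacetal that is stable at −78 °C gives the aldehyde directly, and the α-stereocentre is retained when the crude aldehyde is used immediately without chromatography.

Step 5
Reactants: 3 [4-bromo-2-(bromomethyl)phenoxy](tert-butyl)dimethylsilane, 6 (2S)-2-methyl-3-[(triisopropylsilyl)oxy]propanal
Product: 9 (3S)-1-(5-bromo-2-hydroxyphenyl)-3-methyl-4-[(triisopropylsilyl)oxy]butan-2-one, via o-quinone methide 7 (not isolated), via Breslow intermediate 8 (not isolated)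
Conditions: 6 (1.5 equiv), 3,4,5-trimethylthiazolium iodide (20 mol%), CsF (2.2 equiv), 18-crown-6 (20 mol%), CH2Cl2, 0 → 23 °C, 3 added over 4 h by syringe pump; pH 7 buffer quench
Reagents that add atoms: none
Why: Proposed new method: the thiazol-2-ylidene (from the thiazolium salt and fluoride) converts aldehyde 6 into Breslow intermediate 8, an acyl anion equivalent, while fluoride removes the aryl silyl group of 3 and the phenoxide expels bromide to give o-quinone methide 7; 1,4-addition of the nucleophilic carbon of 8 to the exocyclic CH2 of 7 is driven by re-aromatisation, and collapse of the adduct releases the carbene and ketone 9, so two natively electrophilic carbons are joined; the closest known reaction type is the carbene-catalysed acyl anion (Stetter-type) addition to fluoride-generated o-quinone methides, here extended to an α-stereogenic β-silyloxy aliphatic aldehyde, whose (S) centre should survive because neither formation of 8 nor the C–C bond formation touches the α-C–H and no amine base is present; no new stereocentre is formed.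

Step 6
Reactants: 9 (3S)-1-(5-bromo-2-hydroxyphenyl)-3-methyl-4-[(triisopropylsilyl)oxy]butan-2-one
Product: 10 4-bromo-2-[(2R,3S)-2-hydroxy-3-methyl-4-[(triisopropylsilyl)oxy]butyl]phenol
Conditions: LiBH(s-Bu)3 (2.5 equiv), THF, −78 °C; then H2O2, pH 7 buffer, 0 °C; chromatography
Reagents that add atoms: none
Why: Felkin–Anh-controlled ketone reduction, in which the bulky hydride (after deprotonating the phenol) attacks anti to the CH2OTIPS group of the α-stereocentre and sets the new carbinol as (R), i.e. 2,3-anti (expected about 5:1 or better, minor syn isomer removed by chromatography).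

Step 7
Reactants: 10 4-bromo-2-[(2R,3S)-2-hydroxy-3-methyl-4-[(triisopropylsilyl)oxy]butyl]phenol
Product: 12 (2S)-2-[(2S)-5-bromo-2,3-dihydro-1-benzofuran-2-yl]propan-1-ol, via TIPS ether 11 (not isolated)
Conditions: PPh3 (1.5 equiv), DIAD (1.5 equiv), THF, 0 → 23 °C; then Bu4NF (3 equiv), 23 °C
Reagents that add atoms: none
Why: Intramolecular Mitsunobu etherification, in which the phenol displaces the activated secondary alcohol in a 5-exo-tet SN2 closure with inversion and so turns the (R)-carbinol into the (S)-configured C2 of the dihydrobenzofuran; fluoride then cleaves the TIPS ether in the same flask.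

Step 8
Reactants: 12 (2S)-2-[(2S)-5-bromo-2,3-dihydro-1-benzofuran-2-yl]propan-1-ol, 13 (2E)-3-(4-hydroxyphenyl)prop-2-enoic acid (p-coumaric acid)
Product: 14 (2S)-2-[(2S)-5-bromo-2,3-dihydro-1-benzofuran-2-yl]propyl (2E)-3-(4-hydroxyphenyl)prop-2-enoate
Conditions: 13 (1.2 equiv), PPh3 (1.3 equiv), DIAD (1.3 equiv, slow addition), THF, 0 → 23 °C
Reagents that add atoms: none
Why: Mitsunobu esterification selects the carboxylic acid (pKa about 4.5) over the phenol (pKa about 10) as pronucleophile, so unprotected p-coumaric acid acylates the primary alcohol directly; the reacting CH2 is not stereogenic and the E-alkene is untouched.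

Step 9
Reactants: 14 (2S)-2-[(2S)-5-bromo-2,3-dihydro-1-benzofuran-2-yl]propyl (2E)-3-(4-hydroxyphenyl)prop-2-enoate, 15 prop-2-enoic acid (acrylic acid)
Product: 16 (2E)-3-[(2S)-2-[(2S)-1-{[(2E)-3-(4-hydroxyphenyl)prop-2-enoyl]oxy}propan-2-yl]-2,3-dihydro-1-benzofuran-5-yl]prop-2-enoic acid (CNP0224846.1)
Conditions: 15 (3 equiv), Pd(OAc)2 (5 mol%), P(o-tol)3 (12 mol%), Et3N (5 equiv), DMF, 100 °C; 1 M HCl work-up
Reagents that add atoms: none
Why: Mizoroki–Heck reaction, in which zerovalent palladium inserts into the aryl C–Br bond and syn-insertion of acrylate followed by syn-β-hydride elimination gives the (E)-arylacrylic acid; the monosubstituted acrylate reacts far faster than the 1,2-disubstituted coumarate alkene and, as its carboxylate, resists oxa-Michael addition by the free phenol.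

**Compound list**
1 | 4-bromo-2-methylphenol | Cc1cc(Br)ccc1O | starting material
2 | (4-bromo-2-methylphenoxy)(tert-butyl)dimethylsilane | Cc1cc(Br)ccc1O[Si](C)(C)C(C)(C)C | intermediate
3 | [4-bromo-2-(bromomethyl)phenoxy](tert-butyl)dimethylsilane | BrCc1cc(Br)ccc1O[Si](C)(C)C(C)(C)C | intermediate
4 | methyl (2S)-3-hydroxy-2-methylpropanoate | C[C@@H](CO)C(=O)OC | starting material
5 | methyl (2S)-2-methyl-3-[(triisopropylsilyl)oxy]propanoate | C[C@@H](CO[Si](C(C)C)(C(C)C)C(C)C)C(=O)OC | intermediate
6 | (2S)-2-methyl-3-[(triisopropylsilyl)oxy]propanal | C[C@@H](CO[Si](C(C)C)(C(C)C)C(C)C)C=O | intermediate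
7 | o-quinone methide 4-bromo-6-methylidenecyclohexa-2,4-dien-1-one (formed in the flask) | C=C1C=C(Br)C=CC1=O | intermediate
8 | Breslow intermediate (2S)-2-methyl-1-(3,4,5-trimethyl-1,3-thiazol-2(3H)-ylidene)-3-[(triisopropylsilyl)oxy]propan-1-ol (formed in the flask, enol geometry undefined) | OC(=C1SC(C)=C(C)N1C)[C@@H](C)CO[Si](C(C)C)(C(C)C)C(C)C | intermediate
9 | (3S)-1-(5-bromo-2-hydroxyphenyl)-3-methyl-4-[(triisopropylsilyl)oxy]butan-2-one | C[C@@H](CO[Si](C(C)C)(C(C)C)C(C)C)C(=O)Cc1cc(Br)ccc1O | intermediate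
10 | 4-bromo-2-[(2R,3S)-2-hydroxy-3-methyl-4-[(triisopropylsilyl)oxy]butyl]phenol | C[C@@H](CO[Si](C(C)C)(C(C)C)C(C)C)[C@H](O)Cc1cc(Br)ccc1O | intermediate
11 | {[(2S)-2-[(2S)-5-bromo-2,3-dihydro-1-benzofuran-2-yl]propyl]oxy}triisopropylsilane (formed in the flask) | C[C@@H](CO[Si](C(C)C)(C(C)C)C(C)C)[C@@H]1Cc2cc(Br)ccc2O1 | intermediate
12 | (2S)-2-[(2S)-5-bromo-2,3-dihydro-1-benzofuran-2-yl]propan-1-ol | C[C@@H](CO)[C@@H]1Cc2cc(Br)ccc2O1 | intermediate
13 | (2E)-3-(4-hydroxyphenyl)prop-2-enoic acid (p-coumaric acid) | OC(=O)/C=C/c1ccc(O)cc1 | starting material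
14 | (2S)-2-[(2S)-5-bromo-2,3-dihydro-1-benzofuran-2-yl]propyl (2E)-3-(4-hydroxyphenyl)prop-2-enoate | C[C@@H](COC(=O)/C=C/c1ccc(O)cc1)[C@@H]1Cc2cc(Br)ccc2O1 | intermediate
15 | prop-2-enoic acid (acrylic acid) | C=CC(=O)O | starting material
16 | (2E)-3-[(2S)-2-[(2S)-1-{[(2E)-3-(4-hydroxyphenyl)prop-2-enoyl]oxy}propan-2-yl]-2,3-dihydro-1-benzofuran-5-yl]prop-2-enoic acid | C[C@@H](COC(=O)/C=C/c1ccc(O)cc1)[C@@H]1Cc2cc(/C=C/C(=O)O)ccc2O1 | target

**Totals and risks**
Total step count: 9. Longest linear sequence: 7 steps (1 → 2 → 3 → 9 → 10 → 12 → 14 → 16; the branch 4 → 5 → 6 → 9 is equally long).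

Steps most likely to fail:

Step 5 (key C–C bond). The o-quinone methide can oligomerise or alkylate the carbene or the product phenoxide, the α-branched aldehyde forms its Breslow intermediate slowly, and the α-centre of 6 or 9 may epimerise. The fallback sets out from 6 and comes back at 9, replacing the catalytic acyl anion by a stoichiometric dithiane anion. Aldehyde 6 is condensed with propane-1,3-dithiol (BF3·OEt2, CH2Cl2, −78 °C) to 2-[(2S)-1-[(triisopropylsilyl)oxy]propan-2-yl]-1,3-dithiane F1. F1 is lithiated (t-BuLi, THF/HMPA, −78 °C) and alkylated with 3 to 2-{5-bromo-2-[(tert-butyldimethylsilyl)oxy]benzyl}-2-[(2S)-1-[(triisopropylsilyl)oxy]propan-2-yl]-1,3-dithiane F2. MeI/CaCO3 in aqueous MeCN unmasks (3S)-1-{5-bromo-2-[(tert-butyldimethylsilyl)oxy]phenyl}-3-methyl-4-[(triisopropylsilyl)oxy]butan-2-one F3, and KHF2 in MeOH removes only the aryl silyl ether to give 9.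

Step 6 (Felkin selectivity). Discrimination between CH3 and CH2OTIPS at the α-carbon may be modest. The fallback sets out from 9 and comes back at 10, replacing stereoselective reduction by stereochemical correction. Ketone 9 is reduced without demands on selectivity (NaBH4, MeOH, −20 °C) and 10 is separated. The syn epimer 4-bromo-2-[(2S,3S)-2-hydroxy-3-methyl-4-[(triisopropylsilyl)oxy]butyl]phenol F4 is silylated on the phenol only (TBSCl, imidazole, CH2Cl2, 0 °C) to (2S,3S)-1-{5-bromo-2-[(tert-butyldimethylsilyl)oxy]phenyl}-3-methyl-4-[(triisopropylsilyl)oxy]butan-2-ol F5. Intermolecular Mitsunobu reaction with 4-nitrobenzoic acid (PPh3, DIAD, THF) inverts the carbinol to (2R,3S)-1-{5-bromo-2-[(tert-butyldimethylsilyl)oxy]phenyl}-3-methyl-4-[(triisopropylsilyl)oxy]butan-2-yl 4-nitrobenzoate F6. K2CO3 in MeOH then removes the ester and the aryl silyl ether in one operation to give 10.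

Step 9 (Heck on the unprotected coumarate). Competing arylation of the coumarate alkene or sluggish oxidative addition into the electron-rich aryl bromide could lower the yield. The fallback sets out from 12 and comes back at 16, installing the acrylate before the coumarate. Heck coupling of 12 with tert-butyl acrylate (Pd(OAc)2, P(o-tol)3, Et3N, DMF, 100 °C) gives tert-butyl (2E)-3-{(2S)-2-[(2S)-1-hydroxypropan-2-yl]-2,3-dihydro-1-benzofuran-5-yl}prop-2-enoate F7. Mitsunobu esterification with 13 (PPh3, DIAD, THF) gives tert-butyl (2E)-3-[(2S)-2-[(2S)-1-{[(2E)-3-(4-hydroxyphenyl)prop-2-enoyl]oxy}propan-2-yl]-2,3-dihydro-1-benzofuran-5-yl]prop-2-enoate F8. CF3CO2H in CH2Cl2 at 0 °C cleaves the tert-butyl ester to give 16.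

**Further compounds**
F1 | step 5 | 2-[(2S)-1-[(triisopropylsilyl)oxy]propan-2-yl]-1,3-dithiane | C[C@@H](CO[Si](C(C)C)(C(C)C)C(C)C)C1SCCCS1
F2 | step 5 | 2-{5-bromo-2-[(tert-butyldimethylsilyl)oxy]benzyl}-2-[(2S)-1-[(triisopropylsilyl)oxy]propan-2-yl]-1,3-dithiane | C[C@@H](CO[Si](C(C)C)(C(C)C)C(C)C)C1(Cc2cc(Br)ccc2O[Si](C)(C)C(C)(C)C)SCCCS1
F3 | step 5 | (3S)-1-{5-bromo-2-[(tert-butyldimethylsilyl)oxy]phenyl}-3-methyl-4-[(triisopropylsilyl)oxy]butan-2-one | C[C@@H](CO[Si](C(C)C)(C(C)C)C(C)C)C(=O)Cc1cc(Br)ccc1O[Si](C)(C)C(C)(C)C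
F4 | step 6 | 4-bromo-2-[(2S,3S)-2-hydroxy-3-methyl-4-[(triisopropylsilyl)oxy]butyl]phenol | C[C@@H](CO[Si](C(C)C)(C(C)C)C(C)C)[C@@H](O)Cc1cc(Br)ccc1O
F5 | step 6 | (2S,3S)-1-{5-bromo-2-[(tert-butyldimethylsilyl)oxy]phenyl}-3-methyl-4-[(triisopropylsilyl)oxy]butan-2-ol | C[C@@H](CO[Si](C(C)C)(C(C)C)C(C)C)[C@@H](O)Cc1cc(Br)ccc1O[Si](C)(C)C(C)(C)C
F6 | step 6 | (2R,3S)-1-{5-bromo-2-[(tert-butyldimethylsilyl)oxy]phenyl}-3-methyl-4-[(triisopropylsilyl)oxy]butan-2-yl 4-nitrobenzoate | C[C@@H](CO[Si](C(C)C)(C(C)C)C(C)C)[C@H](OC(=O)c1ccc(cc1)[N+](=O)[O-])Cc1cc(Br)ccc1O[Si](C)(C)C(C)(C)C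
F7 | step 9 | tert-butyl (2E)-3-{(2S)-2-[(2S)-1-hydroxypropan-2-yl]-2,3-dihydro-1-benzofuran-5-yl}prop-2-enoate | C[C@@H](CO)[C@@H]1Cc2cc(/C=C/C(=O)OC(C)(C)C)ccc2O1
F8 | step 9 | tert-butyl (2E)-3-[(2S)-2-[(2S)-1-{[(2E)-3-(4-hydroxyphenyl)prop-2-enoyl]oxy}propan-2-yl]-2,3-dihydro-1-benzofuran-5-yl]prop-2-enoate | C[C@@H](COC(=O)/C=C/c1ccc(O)cc1)[C@@H]1Cc2cc(/C=C/C(=O)OC(C)(C)C)ccc2O1
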